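## Retrosynthetic overview
1. Target ⇒ its dipotassium salt ⇒ hydrogenolysis of three benzyl ethers ⇒ double O-sulfation of 5,7,3'-tri-O-benzylquercetin, in which only 3-OH and 4'-OH are free.
2. 4'-OH ⇒ MOM ether (acid-labile, orthogonal to benzyl). 3-OH ⇒ oxygenation of C3 of a flavone by epoxidation and isomerisation.
3. Ring C is the only ring built, since rings A and B are bought as arenes. It comes from oxa-Michael closure and dehydrogenation of a 2'-hydroxychalcone.
4. Key C–C bond (Cα–Cβ of the chalcone, later C3–C2) ⇒ intermolecular Claisen–Schmidt aldol condensation of the ring A methyl ketone with the ring B aldehyde.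
5. Ketone ⇒ phloroacetophenone plus BnBr. Aldehyde ⇒ protocatechualdehyde, 4-O-MOM first and 3-O-Bn second.

Assumption: the target has no stereocentre, so there is no enantiomer to control, and the free bis(hydrogen sulfate) drawn is taken as the end point, with dipotassium salt 15 as the storable form.

## Route

Step 1
Reactants: 1 2',4',6'-trihydroxyacetophenone
Product: 2 4',6'-bis(benzyloxy)-2'-hydroxyacetophenone
Conditions: BnBr (2.1 equiv), K2CO3 (2.5 equiv), DMF, 60 °C, 3 h
Reagents that add atoms: benzyl bromide, BrCc1ccccc1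
Why: In this Williamson ether synthesis the para OH and one ortho OH are alkylated, while the last ortho OH is held in a strong hydrogen bond to the ketone and stays free at 2.1 equiv of BnBr; no stereocentre is formed.

Step 2
Reactants: 3 3,4-dihydroxybenzaldehyde
Product: 4 3-hydroxy-4-(methoxymethoxy)benzaldehyde
Conditions: MOMCl (1.05 equiv), K2CO3 (1.1 equiv), acetone, 0 °C to rt, 12 h
Reagents that add atoms: chloromethyl methyl ether, COCCl
Why: In this regioselective Williamson-type O-alkylation the 4-OH para to the formyl group is about two pKa units more acidic than the 3-OH, so one equivalent of weak base makes only the 4-phenoxide, which takes the MOM group.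

Step 3
Reactants: 4 3-hydroxy-4-(methoxymethoxy)benzaldehyde
Product: 5 3-(benzyloxy)-4-(methoxymethoxy)benzaldehyde
Conditions: BnBr (1.2 equiv), K2CO3 (1.5 equiv), DMF, rt, 6 h
Reagents that add atoms: benzyl bromide, BrCc1ccccc1
Why: This is a Williamson ether synthesis on the only remaining phenol, and the aldehyde and the MOM acetal are inert to K2CO3.

Step 4
Reactants: 2 4',6'-bis(benzyloxy)-2'-hydroxyacetophenone; 5 3-(benzyloxy)-4-(methoxymethoxy)benzaldehyde
Product: 7 (E)-1-[2,4-bis(benzyloxy)-6-hydroxyphenyl]-3-[3-(benzyloxy)-4-(methoxymethoxy)phenyl]prop-2-en-1-one, via aldol adduct 6 (not isolated)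
Conditions: KOH (50% aq, excess), EtOH–THF, rt, 36 h; then cold dilute AcOH to pH 6
Reagents that add atoms: none
Why: In this Claisen–Schmidt (crossed aldol) condensation only ketone 2 can enolise and only aldehyde 5 is a good acceptor, so the fragments join cleanly, and E1cB loss of water from racemic 6 removes the carbinol stereocentre and gives the E-alkene under thermodynamic control.

Step 5
Reactants: 7 (E)-chalcone
Product: 9 5,7-bis(benzyloxy)-2-[3-(benzyloxy)-4-(methoxymethoxy)phenyl]-4H-chromen-4-one, via flavanone 8 (not isolated)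
Conditions: I2 (10 mol %), DMSO, 120 °C, 3 h; aq Na2S2O3 quench
Reagents that add atoms: none
Why: Intramolecular oxa-Michael addition closes ring C to racemic flavanone 8, and iodine-catalysed dehydrogenation with DMSO as terminal oxidant then erases the C2 stereocentre and gives the aromatic 4-pyranone.

Step 6
Reactants: 9 flavone
Product: 11 5,7-bis(benzyloxy)-2-[3-(benzyloxy)-4-(methoxymethoxy)phenyl]-3-hydroxy-4H-chromen-4-one, via flavone 2,3-epoxide 10 (not isolated)
Conditions: DMDO (0.07 M in acetone, 3 × 1.5 equiv), CH2Cl2, 0 °C to rt, 24 h; evaporate; p-TsOH·H2O (5 mol %), CH2Cl2, rt, 30 min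
Reagents that add atoms: dimethyldioxirane, CC1(C)OO1
Why: Neutral dioxirane epoxidation of the enol-ether-like C2=C3 bond gives racemic epoxide 10, whose acid-catalysed opening and tautomerisation give the planar 3-hydroxyflavone, so no stereocentre remains and any early MOM loss is harmless because step 7 removes that group.

Step 7
Reactants: 11 4'-O-MOM flavonol
Product: 12 5,7,3'-tri-O-benzylquercetin
Conditions: conc. HCl (cat.), MeOH–THF (1:1), 50 °C, 3 h
Reagents that add atoms: none
Why: Acid-catalysed acetal exchange with methanol cleaves the MOM group, while aryl benzyl ethers, including the 5-O-benzyl ether, withstand dilute HCl at 50 °C.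

Step 8
Reactants: 12 5,7,3'-tri-O-benzylquercetin
Product: 14 dipotassium 5,7,3'-tri-O-benzylquercetin 3,4'-bissulfate, via bis(pyridinium) salt 13 (not isolated)
Conditions: SO3·pyridine (8 equiv), pyridine, 25 to 45 °C, 16 h; then aq KHCO3, 0 °C, to pH 8; evaporate; C18 reversed-phase silica (H2O to MeOH)
Reagents that add atoms: sulfur trioxide–pyridine complex, O=S(=O)([O-])[n+]1ccccc1; potassium hydrogencarbonate, [K+].OC([O-])=O
Why: In this O-sulfation with an SO3–amine complex the 3-OH and 4'-OH are the only free hydroxyls, so excess reagent drives both to base-stable sulfate monoesters, which are obtained pyridine-free as the dipotassium salt.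

Step 9
Reactants: 14 dipotassium 5,7,3'-tri-O-benzylquercetin 3,4'-bissulfate
Product: 15 dipotassium quercetin 3,4'-bissulfate
Conditions: H2 (1 atm), 10% Pd/C, MeOH–H2O (4:1), rt, 4 h
Reagents that add atoms: none
Why: Catalytic hydrogenolysis cleaves the three aryl benzyl ethers under neutral conditions, and neither the sulfate monoester anions nor the tetrasubstituted C2=C3 bond is reduced.

Step 10
Reactants: 15 dipotassium quercetin 3,4'-bissulfate
Product: 16 quercetin 3,4'-bissulfate
Conditions: sulfonated polystyrene cation-exchange resin (H+ form), H2O, 0–4 °C, short column; freeze-dry at once, store cold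
Reagents that add atoms: none
Why: Cation exchange on a strong-acid resin swaps K+ for H+ without adding soluble acid, and working cold and fast outruns self-catalysed hydrolysis of the sulfate esters.

## Compound list
1 | 2',4',6'-trihydroxyacetophenone (phloroacetophenone) | CC(=O)c1c(O)cc(O)cc1O | starting material
2 | 4',6'-bis(benzyloxy)-2'-hydroxyacetophenone | CC(=O)c1c(O)cc(OCc2ccccc2)cc1OCc1ccccc1 | intermediate
3 | 3,4-dihydroxybenzaldehyde (protocatechualdehyde) | O=Cc1ccc(O)c(O)c1 | starting material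
4 | 3-hydroxy-4-(methoxymethoxy)benzaldehyde | O=Cc1ccc(OCOC)c(O)c1 | intermediate
5 | 3-(benzyloxy)-4-(methoxymethoxy)benzaldehyde | O=Cc1ccc(OCOC)c(OCc2ccccc2)c1 | intermediate
6 | racemic aldol adduct 1-[2,4-bis(benzyloxy)-6-hydroxyphenyl]-3-[3-(benzyloxy)-4-(methoxymethoxy)phenyl]-3-hydroxypropan-1-one (not isolated) | O=C(CC(O)c1ccc(OCOC)c(OCc2ccccc2)c1)c1c(O)cc(OCc2ccccc2)cc1OCc1ccccc1 | intermediate
7 | (E)-1-[2,4-bis(benzyloxy)-6-hydroxyphenyl]-3-[3-(benzyloxy)-4-(methoxymethoxy)phenyl]prop-2-en-1-one (chalcone) | O=C(/C=C/c1ccc(OCOC)c(OCc2ccccc2)c1)c1c(O)cc(OCc2ccccc2)cc1OCc1ccccc1 | intermediate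
8 | racemic flavanone 5,7-bis(benzyloxy)-2-[3-(benzyloxy)-4-(methoxymethoxy)phenyl]chroman-4-one (not isolated) | O=C1CC(c2ccc(OCOC)c(OCc3ccccc3)c2)Oc2cc(OCc3ccccc3)cc(OCc3ccccc3)c12 | intermediate
9 | flavone 5,7-bis(benzyloxy)-2-[3-(benzyloxy)-4-(methoxymethoxy)phenyl]-4H-chromen-4-one | O=c1cc(-c2ccc(OCOC)c(OCc3ccccc3)c2)oc2cc(OCc3ccccc3)cc(OCc3ccccc3)c12 | intermediate
10 | racemic 2,3-epoxide of flavone 9, oxirane cis-fused on C2–C3 of ring C (not isolated) | O=C1C2OC2(c3ccc(OCOC)c(OCc4ccccc4)c3)Oc3cc(OCc4ccccc4)cc(OCc4ccccc4)c13 | intermediate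
11 | 5,7-bis(benzyloxy)-2-[3-(benzyloxy)-4-(methoxymethoxy)phenyl]-3-hydroxy-4H-chromen-4-one | O=c1c(O)c(-c2ccc(OCOC)c(OCc3ccccc3)c2)oc2cc(OCc3ccccc3)cc(OCc3ccccc3)c12 | intermediate
12 | 5,7,3'-tri-O-benzylquercetin (3-OH and 4'-OH free) | O=c1c(O)c(-c2ccc(O)c(OCc3ccccc3)c2)oc2cc(OCc3ccccc3)cc(OCc3ccccc3)c12 | intermediate
13 | bis(pyridinium) 5,7,3'-tri-O-benzylquercetin 3,4'-bissulfate (not isolated) | O=c1c(OS(=O)(=O)[O-])c(-c2ccc(OS(=O)(=O)[O-])c(OCc3ccccc3)c2)oc2cc(OCc3ccccc3)cc(OCc3ccccc3)c12.c1cc[nH+]cc1.c1cc[nH+]cc1 | intermediate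
14 | dipotassium 5,7,3'-tri-O-benzylquercetin 3,4'-bissulfate | O=c1c(OS(=O)(=O)[O-])c(-c2ccc(OS(=O)(=O)[O-])c(OCc3ccccc3)c2)oc2cc(OCc3ccccc3)cc(OCc3ccccc3)c12.[K+].[K+] | intermediate
15 | dipotassium quercetin 3,4'-bissulfate | O=c1c(OS(=O)(=O)[O-])c(-c2ccc(OS(=O)(=O)[O-])c(O)c2)oc2cc(O)cc(O)c12.[K+].[K+] | intermediate
16 | quercetin 3,4'-bissulfate (achiral) | O=c1c(OS(=O)(=O)O)c(-c2ccc(OS(=O)(=O)O)c(O)c2)oc2cc(O)cc(O)c12 | target

## Counts and risks
Total step count: 10.
Longest linear sequence: 9 steps (3 → 4 → 5 → 7 → 9 → 11 → 12 → 14 → 15 → 16).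

**Step 5.** Traces of HI at 120 °C may cleave the MOM acetal or the 5-O-benzyl ether next to the carbonyl. The fallback sets out from chalcone 7 and comes back at flavone 9, with ring closure and oxidation done separately. Chalcone 7 is isomerised with NaOAc in refluxing EtOH to flavanone 8, which is now isolated and crystallised. Flavanone 8 is then dehydrogenated by hydride abstraction with DDQ in refluxing dioxane, so no iodine, acid or DMSO is present. New compounds on this detour: none F0.

**Step 6.** The C2=C3 bond is a sluggish partner for DMDO, and long exposure invites oxidation of benzylic C–H bonds. The fallback sets out from flavone 9 and comes back at flavonol 11. Instead of oxidising the alkene, C3–H is deprotonated with LiN(iPr)2 in THF at −78 °C to give the 3-lithioflavone F1. This is trapped with B(OMe)3 and, on addition of AcOH, gives the dimethyl flavon-3-ylboronate F2. Oxidation of the C–B bond in the same flask with 30% H2O2 (0 °C to rt) delivers 11.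

**Step 8.** The hydrogen-bonded 3-OH may be sulfated incompletely, and mono- and bis-sulfate salts are hard to separate. The fallback sets out from diol 12 and comes back at dipotassium salt 14. Diol 12 is treated with 2,2,2-trichloroethyl chlorosulfate, Et3N and DMAP in THF to give the neutral bis(2,2,2-trichloroethyl sulfate) diester F3, which is purified on ordinary silica gel. Zn dust and HCO2NH4 in MeOH then remove both trichloroethyl groups by reductive fragmentation to give the diammonium bissulfate F4. Evaporation with aqueous KHCO3 exchanges ammonium for potassium and gives 14.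

## Further compounds
F0 | step 5 | none | none
F1 | step 6 | 5,7-bis(benzyloxy)-2-[3-(benzyloxy)-4-(methoxymethoxy)phenyl]-3-lithio-4H-chromen-4-one | O=c1c([Li])c(-c2ccc(OCOC)c(OCc3ccccc3)c2)oc2cc(OCc3ccccc3)cc(OCc3ccccc3)c12
F2 | step 6 | dimethyl {5,7-bis(benzyloxy)-2-[3-(benzyloxy)-4-(methoxymethoxy)phenyl]-4-oxo-4H-chromen-3-yl}boronate | O=c1c(B(OC)OC)c(-c2ccc(OCOC)c(OCc3ccccc3)c2)oc2cc(OCc3ccccc3)cc(OCc3ccccc3)c12
F3 | step 8 | 5,7,3'-tri-O-benzylquercetin 3,4'-bis(2,2,2-trichloroethyl sulfate) | O=c1c(OS(=O)(=O)OCC(Cl)(Cl)Cl)c(-c2ccc(OS(=O)(=O)OCC(Cl)(Cl)Cl)c(OCc3ccccc3)c2)oc2cc(OCc3ccccc3)cc(OCc3ccccc3)c12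
F4 | step 8 | diammonium 5,7,3'-tri-O-benzylquercetin 3,4'-bissulfate | O=c1c(OS(=O)(=O)[O-])c(-c2ccc(OS(=O)(=O)[O-])c(OCc3ccccc3)c2)oc2cc(OCc3ccccc3)cc(OCc3ccccc3)c12.[NH4+].[NH4+]
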